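At the reading time of 15 min the three flasks differ in how they spend one charge of coupling partner.

| setting | delta | gamma | cedar | oak | ash |
|---|---|---|---|---|---|
| substrate | 0.12 M | 0.18 M | 0.24 M | 0.24 M | 0.24 M |
| coupling partner | 1 equiv | 1 equiv | 1.00 equiv | 1.00 equiv | 1.00 equiv |
| temperature | 0 °C | 20 °C | 5 °C |  | 35 °C |
| remark | run made earlier | run made earlier |  | at 5 °C until 8.0 min, from then on at 35 °C |  |
| time |  |  | 15 min | 15 min | 15 min |

| run | time / min | target / % |
|---|---|---|
| delta | 2.00 | 7 |
| delta | 4.00 | 8 |
| delta | 6.00 | 13 |
| delta | 8.00 | 16 |
| delta | 10.0 | 17 |
| delta | 12.0 | 22 |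
| delta | 15.0 | 25 |
| gamma | 0.667 | 11 |
| gamma | 1.00 | 19 |
| gamma | 1.33 | 23 |
| gamma | 2.00 | 27 |
| gamma | 3.00 | 34 |
| gamma | 5.00 | 38 |
| gamma | 8.00 | 38 |

(each reading ± 2 percentage points)

- a reading or a percentage of target counts all its forms, free or not

- the best flask by amount of target, in percent of the substrate charged; "all alike" if 1.5 percentage points covers them all (cedar / oak / ash / all alike)
- amount of target at the end, in percent of the substrate charged, cedar
- amount of target at the end, in percent of the substrate charged, oak
- amount of target at the end, in percent of the substrate charged, ash

Work with the substrate left, not the target made: take the natural log of one over the fraction left, a count that adds up from stage to stage. Gamma goes flat at 38%, which I read as partner lost, and its count there is 0.478. This count at the flat, what one charge of partner buys before it is lost, is the stop number.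

Gamma's count rises at 0.211 /min over its first stretch, so I read a loss of partner at about 0.441 /min. Delta's count rises at 0.0218 /min up to 8.00 min, then at 0.0162 /min. Within the scatter, that reads as a loss of about 0.0396 /min and a stop number of 0.550.

By my own reckoning, spacing the loss evenly by ratio gives 0.0724 /min at 5 °C. So 56.0% of the partner escapes loss up to 8.0 min, and 33.8% up to 15 min. Cedar's charge is twice delta's. If the stop number doubles with it, cedar gives 51.7%. Oak, finishing its remaining partner at gamma's stop number, gives 52.8%.

The doubling is the weak link: coupling spends partner too, and delta and gamma differ in strength and temperature together. With the square root of the strength instead, cedar gives 40.2% and oak 45.7%. I commit to those, with ash at gamma's 38%, and oak best.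

The forecast differs on the winner. It gives cedar 45% (38% to 53%), oak 36% (29% to 46%) and ash 32% (22% to 42%): “Cedar is probably best.”

The flasks give cedar 38.6%, oak 41.7% and ash 32.7%, so oak is best.

    substrate + coupling partner → target, rate k1*[substrate]*[coupling partner]^0.5 (k = 0.120 /M^0.5/min, Ea = 69.0 kJ/mol)
    coupling partner + target ⇌ idle adduct, settled at all times (K = 10.0 /M, ΔH = −52.0 kJ/mol)
    coupling partner → decomposed reagent (k = 0.0900 /min, Ea = 85.0 kJ/mol)
    (constants at 5 °C)

Ash's count at the end is 0.395, below gamma's stop number of 0.478, and its partner, the limiting reagent, stands at 0%. Just after the start of ash, the reaction of partner to decomposed reagent uses partner 3.0 times as fast as coupling does. That reaction is the main reason for ash's low figure: without it ash gives 98.5%.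

For ash with 2.50 equiv of partner, scaling ash's count by the square root of the partner charge gives a target of 46.5%, and scaling it by the charge itself gives 62.8%. That flask gives 53.8%, with partner at 0%.

The earlier runs and the new flask were computed on assumed constants; scatter was added.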